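**Retrosynthetic overview**
1. Target 23 ⇐ sulfone 22: the C6=C7 bond of the ring-B diene is made last by loss of PhSO2H from C6.
2. 22 ⇐ epoxy diene 20: rings A then B close in one epoxide-triggered cation–olefin bicyclisation (C4–C5, C9–C10), as in the cyclisation of a squalene 2,3-epoxide terminus.
3. 20 ⇐ bromide 13 + epoxygeranyl sulfone 16: the only fragment union is C6–C7, inside the future ring B and not at the C11–C12 linker.
4. 13 ⇐ acyclic diepoxide 11: ring D (oxepane) then ring C close in one epoxonium cascade of the 1,5-diepoxide, ended by hydride capture that sets C14.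
5. 11 ⇐ farnesyl phenyl sulfone + ethyl 4-bromo-2-methylbut-2-enoate; all absolute configuration comes from two Shi epoxidations (C17, C18, C21; C3).

Numbering used: decalin C1–C10 (C3 carbinol, C4 gem-dimethyl, C8 methyl), linker C11–C12, ring C C13–C18 (C13 bears the linker, C14 CHMe, C17 CH–O, C18 C–Me), ring D C19–C22 plus O (C21 carbonyl, C22 gem-dimethyl).
Assumption: the enantiomer of the D-fructose-derived Shi ketone gives the (S)-epoxide series with these trisubstituted alkenes.

Step 1
Reactants: 1 (2E,6E)-farnesyl bromide; 2 sodium benzenesulfinate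
Product: 3 (2E,6E)-farnesyl phenyl sulfone
Conditions: PhSO2Na, DMF, 23 °C
Reagents that add atoms: none
Why: SN2 S-alkylation of the sulfinate by the primary allylic bromide (sulfone synthesis) keeps both E alkenes and creates no stereocentre.

Step 2
Reactants: 3 (2E,6E)-farnesyl phenyl sulfone
Product: 4 (2E,6S,7S,10S)-6,7:10,11-diepoxyfarnesyl phenyl sulfone
Conditions: ent-Shi ketone (0.6 equiv), Oxone (2KHSO5·KHSO4·K2SO4), K2CO3, Bu4NHSO4, MeCN/CH2(OMe)2/aq. Na2B4O7 buffer, 0 °C
Reagents that add atoms: Oxone, active salt potassium peroxymonosulfate, [K+].[O-]S(=O)(=O)OO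
Why: Shi asymmetric epoxidation: the chiral dioxirane attacks the two electron-rich trisubstituted alkenes through a spiro transition state from one enantioface and so sets C17, C18 and C21 (all S), while the C13=C14 alkene is deactivated by the allylic sulfone.

Step 3
Reactants: 4 (2E,6S,7S,10S)-6,7:10,11-diepoxyfarnesyl phenyl sulfone; 5 ethyl (E)-4-bromo-2-methylbut-2-enoate
Product: 7 ethyl (2E,6E,10S,11S,14S)-10,11:14,15-diepoxy-2,7,11,15-tetramethyl-5-(phenylsulfonyl)hexadeca-2,6-dienoate (both C5 epimers), via lithio sulfone 6 (not isolated)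
Conditions: n-BuLi (1.05 equiv), THF, −78 °C; then 5, −78 → −40 °C
Reagents that add atoms: none
Why: Julia-type alkylation of the alpha-sulfonyl allyl anion at its alpha carbon by SN2 displacement on the gamma-bromo enoate builds the tail-to-tail C11–C12 bond with the E enoate intact; the new sulfonyl-bearing centre is removed in step 4.

Step 4
Reactants: 7 ethyl (2E,6E,10S,11S,14S)-10,11:14,15-diepoxy-2,7,11,15-tetramethyl-5-(phenylsulfonyl)hexadeca-2,6-dienoate
Product: 9 (2E,6E,10S,11S,14S)-10,11:14,15-diepoxy-2,7,11,15-tetramethylhexadeca-2,6-dien-1-ol, via hydroxy sulfone 8 (not isolated)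
Conditions: LiEt3BH (2.3 equiv), THF, −78 °C; then PdCl2(dppp) (5 mol %), LiEt3BH (1.5 equiv), −20 → 0 °C
Reagents that add atoms: none
Why: LiEt3BH first reduces the conjugated ester 1,2 to the allylic alkoxide and then acts as hydride donor in the palladium-catalysed reductive cleavage of the allylic sulfone (pi-allylpalladium attacked at the less substituted terminus, so the E trisubstituted alkene stays in place), both faster at or below 0 °C than hydride opening of the hindered trisubstituted epoxides; no stereocentre is touched.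

Step 5
Reactants: 9 (2E,6E,10S,11S,14S)-10,11:14,15-diepoxy-2,7,11,15-tetramethylhexadeca-2,6-dien-1-ol
Product: 11 (2E,6E,10S,11S,14S)-1-bromo-10,11:14,15-diepoxy-2,7,11,15-tetramethylhexadeca-2,6-diene, via mesylate 10 (not isolated)
Conditions: MsCl, Et3N, THF, −40 °C; then LiBr, −40 → 0 °C
Reagents that add atoms: lithium bromide, [Li+].[Br-]
Why: Mesylation of the primary allylic alcohol and SN2 exchange by bromide give the allylic bromide without touching the acid-sensitive epoxides or the alkene geometry.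

Step 6
Reactants: 11 (2E,6E,10S,11S,14S)-1-bromo-10,11:14,15-diepoxy-2,7,11,15-tetramethylhexadeca-2,6-diene
Product: 13 (3S,5aS,6R,7R,9aS)-6-[(3E)-5-bromo-4-methylpent-3-en-1-yl]-2,2,5a,7-tetramethyl-3-(triethylsilyloxy)decahydro-1-benzoxepine, via C14 carbocation 12 (not isolated)
Conditions: Et3SiOTf (1.2 equiv), 2,6-di-tert-butyl-4-methylpyridine (1.5 equiv), Et3SiH (10 equiv), CH2Cl2, −78 °C; aq. NaHCO3
Reagents that add atoms: triethylsilyl triflate, CC[Si](CC)(CC)OS(=O)(=O)C(F)(F)F; triethylsilane, CC[SiH](CC)CC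
Why: Proposed new method: Et3Si+ activates the terminal epoxide, the neighbouring epoxide oxygen attacks C22 to give a bicyclic epoxonium ion (ring D), the C13=C14 alkene opens it at C18 with inversion through a chair transition state (ring C; trans fusion from the S,S-epoxide, C13 side chain equatorial from the E alkene), and the tertiary C14 cation takes hydride from Et3SiH on the face away from the axial C18 methyl, which sets the axial C14 methyl and regenerates Et3SiOTf; the closest known chemistry is the silyl-triflate-promoted tandem oxa- and carbacyclisation of 1,5-diepoxides that ends by proton loss, combined with ionic hydrogenation of tertiary cations by silanes, and the alkene next to the CH2Br group is too electron-poor to intercept the cation.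

Step 7
Reactants: 14 geranyl bromide; 2 sodium benzenesulfinate
Product: 15 geranyl phenyl sulfone
Conditions: PhSO2Na, DMF, 23 °C
Reagents that add atoms: none
Why: SN2 S-alkylation of the sulfinate by the primary allylic bromide (sulfone synthesis) keeps the E alkene and creates no stereocentre.

Step 8
Reactants: 15 geranyl phenyl sulfone
Product: 16 (2E,6S)-6,7-epoxy-3,7-dimethyloct-2-en-1-yl phenyl sulfone
Conditions: ent-Shi ketone (0.3 equiv), Oxone (2KHSO5·KHSO4·K2SO4), K2CO3, Bu4NHSO4, MeCN/CH2(OMe)2/aq. Na2B4O7 buffer, 0 °C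
Reagents that add atoms: Oxone, active salt potassium peroxymonosulfate, [K+].[O-]S(=O)(=O)OO
Why: Shi asymmetric epoxidation of the only electron-rich alkene sets the future C3 as S, the alkene next to the sulfone being deactivated.

Step 9
Reactants: 16 (2E,6S)-6,7-epoxy-3,7-dimethyloct-2-en-1-yl phenyl sulfone; 13 (3S,5aS,6R,7R,9aS)-6-[(3E)-5-bromo-4-methylpent-3-en-1-yl]-2,2,5a,7-tetramethyl-3-(triethylsilyloxy)decahydro-1-benzoxepine
Product: 19 (3S,5aS,6R,7R,9aS)-6-[(3E,7E,11S)-11,12-epoxy-4,8,12-trimethyl-6-(phenylsulfonyl)trideca-3,7-dien-1-yl]-2,2,5a,7-tetramethyldecahydro-1-benzoxepin-3-ol (both epimers at the sulfonyl carbon), via lithio sulfone 17 (not isolated), via silyl ether 18 (not isolated)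
Conditions: n-BuLi (1.05 equiv), THF, −78 °C; then 13, −78 → −30 °C; then Bu4NF, THF, 0 → 23 °C
Reagents that add atoms: none
Why: Julia-type sulfone-anion alkylation (SN2 on the primary allylic bromide) joins the halves at C6–C7 inside the future ring B and fluoride then frees the C21 alcohol; the sulfonyl-bearing C6 centre forms as a mixture that is erased in step 12.

Step 10
Reactants: 19 seco alcohol (C21 carbinol)
Product: 20 (5aS,6R,7R,9aS)-6-[(3E,7E,11S)-11,12-epoxy-4,8,12-trimethyl-6-(phenylsulfonyl)trideca-3,7-dien-1-yl]-2,2,5a,7-tetramethyloctahydro-1-benzoxepin-3(2H)-one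
Conditions: Dess–Martin periodinane, NaHCO3, CH2Cl2, 23 °C
Reagents that add atoms: none
Why: Dess–Martin oxidation turns the only free secondary alcohol into the C21 ketone under buffered conditions that spare the epoxide, sulfone and alkenes, before the C3 hydroxyl exists.

Step 11
Reactants: 20 seco ketone
Product: 22 tetracyclic sulfone (target skeleton with PhSO2 at C6, CH2 at C7 and the C8=C9 alkene; both C6 epimers), via C8 carbocation 21 (not isolated)
Conditions: BF3·OEt2 (2.5 equiv), CH2Cl2, −78 → −30 °C; aq. NaHCO3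
Reagents that add atoms: none
Why: Biomimetic epoxide-initiated cation–olefin bicyclisation (Stork–Eschenmoser anti addition through chair-like folding): C5 opens the activated epoxide at C4 with inversion and C9 captures the C10 cation, so the retained 3S oxygen ends equatorial and the 5α-H/10β-methyl trans-decalin is fixed by the epoxide configuration and the two E alkenes, the alkene flanked by the sulfone taking part as allylic sulfones do in acid cyclisations of geranyl and farnesyl sulfones, and loss of H-9 from the C8 cation gives the tetrasubstituted alkene (7-ene and exocyclic isomers are expected to equilibrate to it on warming).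

Step 12
Reactants: 22 tetracyclic sulfone
Product: 23 target CNP0106412.1
Conditions: KOt-Bu (3 equiv), THF, 0 → 23 °C
Reagents that add atoms: none
Why: Base-induced 1,2-elimination of benzenesulfinate (Julia-type sulfone elimination, E1cB-like through the allylic H-7) creates C6=C7 in conjugation with C8=C9 and erases the C6 mixture; no other stereocentre is affected.

**Compound list**
1 | (2E,6E)-farnesyl bromide | BrC/C=C(\C)CC/C=C(\C)CCC=C(C)C | starting material
2 | sodium benzenesulfinate | [Na+].[O-]S(=O)c1ccccc1 | starting material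
3 | (2E,6E)-farnesyl phenyl sulfone | O=S(=O)(c1ccccc1)C/C=C(\C)CC/C=C(\C)CCC=C(C)C | intermediate
4 | (2E,6S,7S,10S)-6,7:10,11-diepoxyfarnesyl phenyl sulfone (trans epoxides) | O=S(=O)(c1ccccc1)C/C=C(\C)CC[C@@H]2O[C@@]2(C)CC[C@@H]3OC3(C)C | intermediate
5 | ethyl (E)-4-bromo-2-methylbut-2-enoate | CCOC(=O)/C(C)=C/CBr | starting material
6 | lithio sulfone from 4 (carbanion alpha to sulfur) | [Li+].O=S(=O)(c1ccccc1)[CH-]/C=C(\C)CC[C@@H]2O[C@@]2(C)CC[C@@H]3OC3(C)C | intermediate
7 | ethyl (2E,6E,10S,11S,14S)-10,11:14,15-diepoxy-2,7,11,15-tetramethyl-5-(phenylsulfonyl)hexadeca-2,6-dienoate, both C5 epimers | CCOC(=O)/C(C)=C/CC(S(=O)(=O)c1ccccc1)/C=C(\C)CC[C@@H]2O[C@@]2(C)CC[C@@H]3OC3(C)C | intermediate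
8 | hydroxy sulfone: (2E,6E,10S,11S,14S)-10,11:14,15-diepoxy-2,7,11,15-tetramethyl-5-(phenylsulfonyl)hexadeca-2,6-dien-1-ol (present as lithium alkoxide), both C5 epimers | OC/C(C)=C/CC(S(=O)(=O)c1ccccc1)/C=C(\C)CC[C@@H]2O[C@@]2(C)CC[C@@H]3OC3(C)C | intermediate
9 | (2E,6E,10S,11S,14S)-10,11:14,15-diepoxy-2,7,11,15-tetramethylhexadeca-2,6-dien-1-ol | OC/C(C)=C/CC/C=C(\C)CC[C@@H]1O[C@@]1(C)CC[C@@H]2OC2(C)C | intermediate
10 | methanesulfonate of 9 | CS(=O)(=O)OC/C(C)=C/CC/C=C(\C)CC[C@@H]1O[C@@]1(C)CC[C@@H]2OC2(C)C | intermediate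
11 | (2E,6E,10S,11S,14S)-1-bromo-10,11:14,15-diepoxy-2,7,11,15-tetramethylhexadeca-2,6-diene | BrC/C(C)=C/CC/C=C(\C)CC[C@@H]1O[C@@]1(C)CC[C@@H]2OC2(C)C | intermediate
12 | C14 tertiary carbocation of the trans-fused oxepane–cyclohexane (triflate ion pair) | BrC/C(C)=C/CC[C@@H]1[C+](C)CC[C@@H]2OC(C)(C)[C@@H](O[Si](CC)(CC)CC)CC[C@]21C.[O-]S(=O)(=O)C(F)(F)F | intermediate
13 | (3S,5aS,6R,7R,9aS)-6-[(3E)-5-bromo-4-methylpent-3-en-1-yl]-2,2,5a,7-tetramethyl-3-(triethylsilyloxy)decahydro-1-benzoxepine (trans fusion; 5a-methyl, side chain and 7-methyl on one face) | BrC/C(C)=C/CC[C@@H]1[C@H](C)CC[C@@H]2OC(C)(C)[C@@H](O[Si](CC)(CC)CC)CC[C@]21C | intermediate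
14 | geranyl bromide | BrC/C=C(\C)CCC=C(C)C | starting material
15 | geranyl phenyl sulfone | O=S(=O)(c1ccccc1)C/C=C(\C)CCC=C(C)C | intermediate
16 | (2E,6S)-6,7-epoxy-3,7-dimethyloct-2-en-1-yl phenyl sulfone | O=S(=O)(c1ccccc1)C/C=C(\C)CC[C@@H]2OC2(C)C | intermediate
17 | lithio sulfone from 16 | [Li+].O=S(=O)(c1ccccc1)[CH-]/C=C(\C)CC[C@@H]2OC2(C)C | intermediate
18 | triethylsilyl ether of 19, both epimers at the sulfonyl carbon | CC1(C)O[C@H]1CC/C(C)=C/C(S(=O)(=O)c2ccccc2)C/C(C)=C/CC[C@@H]3[C@H](C)CC[C@@H]4OC(C)(C)[C@@H](O[Si](CC)(CC)CC)CC[C@]43C | intermediate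
19 | seco alcohol: (3S,5aS,6R,7R,9aS)-6-[(3E,7E,11S)-11,12-epoxy-4,8,12-trimethyl-6-(phenylsulfonyl)trideca-3,7-dien-1-yl]-2,2,5a,7-tetramethyldecahydro-1-benzoxepin-3-ol, both epimers at the sulfonyl carbon | CC1(C)O[C@H]1CC/C(C)=C/C(S(=O)(=O)c2ccccc2)C/C(C)=C/CC[C@@H]3[C@H](C)CC[C@@H]4OC(C)(C)[C@@H](O)CC[C@]43C | intermediate
20 | seco ketone: the 3-ketone of 19 (C21=O) | CC1(C)O[C@H]1CC/C(C)=C/C(S(=O)(=O)c2ccccc2)C/C(C)=C/CC[C@@H]3[C@H](C)CC[C@@H]4OC(C)(C)C(=O)CC[C@]43C | intermediate
21 | C8 tertiary carbocation of the closed trans-decalin (9α-H; C3–O bound to BF3) | C[C+]1[C@H](CC[C@@H]2[C@H](C)CC[C@@H]3OC(C)(C)C(=O)CC[C@]32C)[C@@]2(C)CC[C@H](O[B-](F)(F)F)C(C)(C)[C@@H]2C(S(=O)(=O)c4ccccc4)C1 | intermediate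
22 | tetracyclic sulfone: target skeleton with 3β-OH, 5α-H, 10β-Me, C8=C9 alkene, PhSO2 at C6 (both epimers) and CH2 at C7 | CC1=C(CC[C@@H]2[C@H](C)CC[C@@H]3OC(C)(C)C(=O)CC[C@]32C)[C@@]2(C)CC[C@H](O)C(C)(C)[C@@H]2C(S(=O)(=O)c4ccccc4)C1 | intermediate
23 | CNP0106412.1: (3S,5R,10S)-3-hydroxy-6,8-diene decalin joined through C11–C12 to the (13R,14R,17S,18S)-perhydrobenzoxepin-21-one | CC1=C(CC[C@@H]2[C@H](C)CC[C@@H]3OC(C)(C)C(=O)CC[C@]32C)[C@@]2(C)CC[C@H](O)C(C)(C)[C@@H]2C=C1 | target

**Step count and risks**
Total steps: 12. Longest linear sequence: 10 (steps 1–6, then 9–12).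

Steps most likely to fail:

Step 6 (hydride-terminated epoxonium cascade). Silane capture of the C14 cation may lose to proton loss or give the wrong face. Fallback: cyclise 11 with Me3SiOTf and 2,6-di-tert-butyl-4-methylpyridine alone, so the cascade ends by proton loss and gives an alkene mixture whose main member is the exocyclic-methylene trimethylsilyl ether F1. Then reduce all alkene isomers through their common C14 cation by ionic hydrogenation (CF3CO2H, Et3SiH, CH2Cl2, −20 °C; the silyl ether is lost) to the alcohol F2. Silylation with Et3SiCl and imidazole comes back to the route at 13.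

Step 11 (cationic bicyclisation through the sulfone-deactivated C5=C10 alkene; the C6 epimer that would place the sulfonyl group axial may cyclise poorly). Fallback: start from 20 and switch to the radical manifold. Trivalent titanium (Cp2TiCl, made from Cp2TiCl2 and Mn dust, THF) opens the epoxide homolytically; the tertiary radical, which is far less sensitive to the sulfone, closes rings A and B and ends as the exocyclic 8(17)-alkene F3. RhCl3·3H2O in EtOH (or TsOH in CH2Cl2) then moves the double bond into the ring and returns to 22.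

Step 4 (LiEt3BH in the presence of two epoxides). Fallback: start from 7 and split the operation. Reduce the ester with i-Bu2AlH at −78 °C and isolate the hydroxy sulfone 8. Then remove the sulfone by electron transfer with Na(Hg) and Na2HPO4 in MeOH/THF at −20 °C, which leaves epoxides alone, to arrive at 9. This fallback makes no compound outside the list (F0).

Further compounds
F1 | step 6 | exocyclic-methylene trimethylsilyl ether (C14=CH2 analogue of 13, main alkene isomer) | BrC/C(C)=C/CC[C@@H]1C(=C)CC[C@@H]2OC(C)(C)[C@@H](O[Si](C)(C)C)CC[C@]21C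
F2 | step 6 | C21 alcohol corresponding to 13 (no silyl group) | BrC/C(C)=C/CC[C@@H]1[C@H](C)CC[C@@H]2OC(C)(C)[C@@H](O)CC[C@]21C
F3 | step 11 | exocyclic 8(17)-alkene isomer of 22 (9α-H) | C=C1[C@H](CC[C@@H]2[C@H](C)CC[C@@H]3OC(C)(C)C(=O)CC[C@]32C)[C@@]2(C)CC[C@H](O)C(C)(C)[C@@H]2C(S(=O)(=O)c4ccccc4)C1
F0 | step 4 | none | none
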